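**Retrosynthetic overview**
- The strategy rests on the 4-pyranone ring C: its C4, C3 and C2 lie between the 5,7-dioxygenated ring A (C4a, C8a–O1) and C1' of ring B. Ring C is therefore cut into C4–C4a, C2–C3 and O1–C2 and assembled from phloroglucinol, an arylacetic acid (C3, C4, ring B) and DMF (C2).
- The C3' prenyl group is disconnected last (C3'–CH2, Suzuki–Miyaura coupling). A C3' bromide stands in for it from the start, because the alkene would not survive the Lewis acid or the ether cleavage.
- The ring B oxygens pass through the annulation as methyl ethers (a free 2'-OH would compete for C2) and are exchanged for MOM ethers before the coupling.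
- The arylacetic acid comes from 2-bromo-1,3-dimethoxybenzene by formylation, one-carbon homologation to the nitrile and hydrolysis.
- Ring order: rings A and B are bought as benzene rings; ring C is the only ring formed (step 4).

Key step: step 4

Remark: the target has no stereocentre and no stereogenic double bond, so it is achiral; the single-enantiomer request is met by the structure itself and no stereocontrol is needed.

**Route**

Step 1
Reactants: 1 2-bromo-1,3-dimethoxybenzene
Product: 2 3-bromo-2,4-dimethoxybenzaldehyde
Conditions: Cl2CHOMe, TiCl4, CH2Cl2, 0 °C to rt; then ice/aq HCl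
Reagents that add atoms: dichloromethyl methyl ether, COC(Cl)Cl; water, O
Why: Rieche formylation (Friedel–Crafts reaction of the TiCl4-activated α-chloro ether) can only take place at the equivalent positions C4/C6, ortho to one methoxy group and para to the other, and hydrolysis of the α-chlorobenzyl ether on work-up should release the aldehyde.

Step 2
Reactants: 2 3-bromo-2,4-dimethoxybenzaldehyde
Product: 3 2-(3-bromo-2,4-dimethoxyphenyl)acetonitrile
Conditions: TosMIC, t-BuOK, DME, −50 °C; then MeOH, reflux
Reagents that add atoms: p-toluenesulfonylmethyl isocyanide (TosMIC), Cc1ccc(cc1)S(=O)(=O)C[N+]#[C-]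
Why: Van Leusen reductive cyanation, in which the TosMIC anion adds to the aldehyde and closes to a 4-tosyl-2-oxazoline that excess base opens to an N-(1-tosylalkenyl)formamide, whereupon methanolysis of the formyl group and loss of sulfinate should give the homologous nitrile.

Step 3
Reactants: 3 2-(3-bromo-2,4-dimethoxyphenyl)acetonitrile
Product: 4 2-(3-bromo-2,4-dimethoxyphenyl)acetic acid
Conditions: KOH, EtOH/H2O, reflux; then aq HCl to pH 1
Reagents that add atoms: potassium hydroxide, [K+].[OH-]; water, O
Why: Base hydrolysis of the nitrile through the primary amide to the carboxylate, to which the electron-rich aryl bromide and the methyl ethers are inert.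

Step 4
Reactants: 4 2-(3-bromo-2,4-dimethoxyphenyl)acetic acid; 5 phloroglucinol (anhydrous); 6 N,N-dimethylformamide (source of C2)
Product: 9 3-(3-bromo-2,4-dimethoxyphenyl)-5,7-dihydroxychromen-4-one, via deoxybenzoin 7 (not isolated), via enaminone 8 (not isolated)
Conditions: BF3·OEt2 (neat), 85 °C; cool, DMF, then MsCl in DMF, 70 °C; aq NaOAc work-up
Reagents that add atoms: none
Why: BF3 activates the acid and acylates phloroglucinol at carbon (C4–C4a), any aryl ester formed first being funnelled to the C-acyl product by Fries-type equilibration, so that deoxybenzoin 7 sits in the flask as its six-membered O,O-difluoroboron chelate. DMF and MsCl then form a chloroiminium salt that is attacked by the benzylic enol carbon of the chelate (C2–C3) to give enaminone 8, whose remaining ortho hydroxyl adds to the β-carbon with loss of dimethylamine (O1–C2). The closest known reaction type is the one-pot BF3-mediated Friedel–Crafts acylation and Vilsmeier-type formylative cyclisation of phenols with arylacetic acids to isoflavones. Ring C closes in the 6-endo-trig mode by conjugate addition–elimination and no stereocentre is formed. The step needs mono-C-acylation, which the first acyl group and its boron chelate secure by deactivating ring A, and formylation at the benzylic carbon instead of on ring A, which the chelate secures by acidifying that CH2 (formate esters on oxygen are cleaved on work-up). The symmetry of phloroglucinol makes the two ortho hydroxyls equivalent, the methyl ethers keep the 2'-oxygen from closing a benzofuran, and the C3' bromide is inert to the Lewis acid.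

Step 5
Reactants: 9 3-(3-bromo-2,4-dimethoxyphenyl)-5,7-dihydroxychromen-4-one
Product: 10 3-(3-bromo-2,4-dihydroxyphenyl)-5,7-dihydroxychromen-4-one
Conditions: BBr3 (excess), CH2Cl2, −78 °C to rt; then MeOH/H2O
Reagents that add atoms: none
Why: Lewis-acid ether cleavage, in which BBr3 binds each methoxy oxygen and bromide attacks the methyl group (SN2), should free both ring B phenols while the chromone and the aryl bromide stay intact; it is placed before the prenylation because the alkene would not tolerate it.

Step 6
Reactants: 10 3-(3-bromo-2,4-dihydroxyphenyl)-5,7-dihydroxychromen-4-one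
Product: 11 3-[3-bromo-2,4-bis(methoxymethoxy)phenyl]-5-hydroxy-7-(methoxymethoxy)chromen-4-one
Conditions: MOMCl, i-Pr2NEt, DMF, 0 °C to rt
Reagents that add atoms: chloromethyl methyl ether, COCCl
Why: Williamson-type O-alkylation (MOM ether formation) should cap the 7-, 2'- and 4'-phenols, while the 5-OH, held in a hydrogen bond to the C4 carbonyl, is expected to stay free under amine-base conditions.

Step 7
Reactants: 11 3-[3-bromo-2,4-bis(methoxymethoxy)phenyl]-5-hydroxy-7-(methoxymethoxy)chromen-4-one; 12 prenylboronic acid pinacol ester
Product: 13 5-hydroxy-7-(methoxymethoxy)-3-[2,4-bis(methoxymethoxy)-3-(3-methylbut-2-enyl)phenyl]chromen-4-one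
Conditions: Pd(dppf)Cl2·CH2Cl2 (cat.), K3PO4, THF/H2O, 65 °C
Reagents that add atoms: none
Why: Suzuki–Miyaura coupling of the aryl bromide with the allylic boronate, in which the η3-prenyl(aryl)palladium intermediate should reductively eliminate at its unsubstituted terminus (favoured by the doubly ortho-substituted aryl group and the wide-bite-angle ligand) to give the linear prenyl group, the mild phosphate base sparing the chromone and the MOM ethers.

Step 8
Reactants: 13 5-hydroxy-7-(methoxymethoxy)-3-[2,4-bis(methoxymethoxy)-3-(3-methylbut-2-enyl)phenyl]chromen-4-one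
Product: 14 licoisoflavone A, 5,7-dihydroxy-3-[2,4-dihydroxy-3-(3-methylbut-2-enyl)phenyl]chromen-4-one
Conditions: 3 M aq HCl, MeOH/THF, 40 °C
Reagents that add atoms: none
Why: Acid-catalysed acetal cleavage (transacetalisation to dimethoxymethane) should remove the three MOM ethers under dilute acid at mild temperature, conditions under which the trisubstituted alkene is not expected to add the flanking phenols.

**Compound list**
1 | 2-bromo-1,3-dimethoxybenzene | COc1cccc(OC)c1Br | starting material
2 | 3-bromo-2,4-dimethoxybenzaldehyde | COc1ccc(C=O)c(OC)c1Br | intermediate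
3 | 2-(3-bromo-2,4-dimethoxyphenyl)acetonitrile | COc1ccc(CC#N)c(OC)c1Br | intermediate
4 | 2-(3-bromo-2,4-dimethoxyphenyl)acetic acid | COc1ccc(CC(=O)O)c(OC)c1Br | intermediate
5 | phloroglucinol (benzene-1,3,5-triol) | Oc1cc(O)cc(O)c1 | starting material
6 | N,N-dimethylformamide | CN(C)C=O | starting material
7 | 2-(3-bromo-2,4-dimethoxyphenyl)-1-(2,4,6-trihydroxyphenyl)ethanone (deoxybenzoin, held in the flask as its O,O-difluoroboron chelate) | COc1ccc(CC(=O)c2c(O)cc(O)cc2O)c(OC)c1Br | intermediate
8 | 2-(3-bromo-2,4-dimethoxyphenyl)-3-(dimethylamino)-1-(2,4,6-trihydroxyphenyl)prop-2-en-1-one (enaminone) | COc1ccc(C(=CN(C)C)C(=O)c2c(O)cc(O)cc2O)c(OC)c1Br | intermediate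
9 | 3-(3-bromo-2,4-dimethoxyphenyl)-5,7-dihydroxychromen-4-one | COc1ccc(-c2coc3cc(O)cc(O)c3c2=O)c(OC)c1Br | intermediate
10 | 3-(3-bromo-2,4-dihydroxyphenyl)-5,7-dihydroxychromen-4-one | Oc1cc(O)c2c(c1)occ(-c1ccc(O)c(Br)c1O)c2=O | intermediate
11 | 3-[3-bromo-2,4-bis(methoxymethoxy)phenyl]-5-hydroxy-7-(methoxymethoxy)chromen-4-one | COCOc1cc(O)c2c(c1)occ(-c1ccc(OCOC)c(Br)c1OCOC)c2=O | intermediate
12 | prenylboronic acid pinacol ester, 4,4,5,5-tetramethyl-2-(3-methylbut-2-enyl)-1,3,2-dioxaborolane | CC(C)=CCB1OC(C)(C)C(C)(C)O1 | starting material
13 | 5-hydroxy-7-(methoxymethoxy)-3-[2,4-bis(methoxymethoxy)-3-(3-methylbut-2-enyl)phenyl]chromen-4-one | COCOc1cc(O)c2c(c1)occ(-c1ccc(OCOC)c(CC=C(C)C)c1OCOC)c2=O | intermediate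
14 | licoisoflavone A | CC(C)=CCc1c(O)ccc(-c2coc3cc(O)cc(O)c3c2=O)c1O | target

**Step count**
Total steps: 8. Longest linear sequence: 8 steps (1 to 14); phloroglucinol 5, DMF 6 and boronate 12 enter as bought components.

**Steps most likely to fail**

1. Step 4 (key step). What may go wrong: incomplete acylation or a second acylation of phloroglucinol, partial loss of the ortho methyl ether in hot BF3·OEt2, and formylation of the electron-rich ring A in competition with the benzylic carbon, so that the one-pot sequence delivers a mixture. Fallback, setting out from nitrile 3 (with phloroglucinol 5) and returning at 9: the C4–C4a bond is made separately by a Houben–Hoesch reaction (dry HCl, ZnCl2, Et2O, 0 °C), which should precipitate 2-(3-bromo-2,4-dimethoxyphenyl)-1-(2,4,6-trihydroxyphenyl)ethaniminium chloride F1. Hydrolysis of F1 in hot water should give deoxybenzoin 7, which is now isolated and purified. Compound 7 is then closed in its own operation with BF3·OEt2, DMF and MsCl at 70 °C to give 9, so that acylation and formylative ring closure can be optimised independently.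

2. Step 7. What may go wrong: transfer of the prenyl group through its tertiary carbon (reverse-prenyl isomer), slow oxidative addition at the doubly ortho-substituted bromide, and competing protodeboronation or hydrodebromination. Fallback, setting out from 11 and returning at 13: Stille coupling with allyltributylstannane (Pd(PPh3)4, DMF, 90 °C) should give 3-[3-allyl-2,4-bis(methoxymethoxy)phenyl]-5-hydroxy-7-(methoxymethoxy)chromen-4-one F2; the symmetric allyl group removes the regiochemical question. Olefin cross-metathesis of F2 with excess 2-methyl-2-butene (second-generation ruthenium NHC benzylidene catalyst, CH2Cl2, 40 °C) should then build the trisubstituted alkene and give 13.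

3. Step 8. What may go wrong: acid-catalysed addition of the 2'- or 4'-hydroxyl to the prenyl double bond (closure to a 2,2-dimethylchroman) or hydration of the alkene, in competition with acetal cleavage. Fallback, setting out from 10 and returning at 14, with base-labile protection so that no acid touches the prenyl group: acetylation (Ac2O, pyridine, DMAP, rt) should give 3-(2,4-diacetoxy-3-bromophenyl)-4-oxochromene-5,7-diyl diacetate F3. Stille coupling of F3 under neutral conditions with tributyl(3-methylbut-2-enyl)stannane (Pd(P(t-Bu)3)2, toluene, 90 °C) should give 3-[2,4-diacetoxy-3-(3-methylbut-2-enyl)phenyl]-4-oxochromene-5,7-diyl diacetate F4. Methanolysis of F4 (K2CO3, MeOH, rt, then mild acidification to pH 5) should give 14.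

**Further compounds**
F1 | step 4 | 2-(3-bromo-2,4-dimethoxyphenyl)-1-(2,4,6-trihydroxyphenyl)ethaniminium chloride | COc1ccc(CC(=[NH2+])c2c(O)cc(O)cc2O)c(OC)c1Br.[Cl-]
F2 | step 7 | 3-[3-allyl-2,4-bis(methoxymethoxy)phenyl]-5-hydroxy-7-(methoxymethoxy)chromen-4-one | COCOc1cc(O)c2c(c1)occ(-c1ccc(OCOC)c(CC=C)c1OCOC)c2=O
F3 | step 8 | 3-(2,4-diacetoxy-3-bromophenyl)-4-oxochromene-5,7-diyl diacetate | CC(=O)Oc1cc(OC(C)=O)c2c(c1)occ(-c1ccc(OC(C)=O)c(Br)c1OC(C)=O)c2=O
F4 | step 8 | 3-[2,4-diacetoxy-3-(3-methylbut-2-enyl)phenyl]-4-oxochromene-5,7-diyl diacetate | CC(=O)Oc1cc(OC(C)=O)c2c(c1)occ(-c1ccc(OC(C)=O)c(CC=C(C)C)c1OC(C)=O)c2=O
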